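## Analysis of the target

Artoflavanone is a (2S)-flavanone: a chroman-4-one (ring A fused to the pyranone ring C) that carries a 3,4,5-trimethoxyphenyl ring B at C2. Ring A is substituted at every position except C8: a hydroxyl at C5 (hydrogen-bonded to the C4 carbonyl), a prenyl group at C6, a methoxy group at C7 and the ring oxygen O1 at C8a. C2 is the only stereocentre; it is a benzylic ether carbon β to the carbonyl, so it racemises whenever ring C opens to the 2'-hydroxychalcone under base, strong acid or heat. The prenyl alkene does not tolerate strong acid (it cyclises onto the neighbouring C5 oxygen), hydrogenation or electrophilic halogen, and the four aryl methyl ethers forbid unselective Lewis-acid dealkylation. The synthesis is hard for two reasons: C2 has to be set without relying on the reversible oxa-Michael closure, and a pentasubstituted ring A has to be built with the prenyl group at C6 and not at C8. The route rests on the fact that O1 is an ether oxygen joining the stereocentre C2 to the aromatic carbon C8a. If C8a carries bromine, the C2–O bond can be made beforehand as an ordinary enantiopure benzylic carbinol, and the O1–C8a bond can be formed afterwards without touching the stereocentre.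

## Retrosynthetic reasoning

Flavanone numbering (C2, C3, C4, C4a–C8a) is used for the open-chain compounds as well.

**18 to 17.** The last operation is release of the C5 hydroxyl from its methoxymethyl ether in 17. The oxygen is kept masked until then so that ring A offers no second oxygen nucleophile during ring closure. A free C5 hydroxyl next to a β-hydroxy ketone or a diketone would close the wrong pyranone ring. The acetal is peri to the C4 carbonyl in 17 and should leave under mild acid.

**17 to 16.** The C4 carbonyl is traced back to the carbinol of chromanol 16. Ring closure is thereby carried out on a substrate that has no β-hydroxy ketone and cannot fragment or dehydrate under base. The C4 stereocentre is sacrificial, and the oxidation needs only a neutral reagent that leaves C2 alone.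

**16 to 15 (key disconnection).** The O1–C8a bond is cut, giving the bromoaryl anti-1,3-diol 15. Cutting O1–C2 instead would mean forming the ether at the stereocentre, by a substitution with inversion at a benzylic carbon or by the reversible oxa-Michael addition that causes racemisation. Cutting at the aryl carbon leaves the C2–O bond intact from the moment it is made. The forward reaction is an intramolecular metal-catalysed aryl etherification. It has to choose the C2 hydroxyl over the C4 hydroxyl, and ring size decides that.

**15 to 14 to 13.** The two carbinols are traced to the 1,3-diketone 13 by two separate reductions. The C2 carbonyl lies next to the unhindered ring B and is given to a chiral ruthenium transfer-hydrogenation catalyst, which sets the only stereocentre that survives, to give 14. The C4 carbonyl is flanked by bromine and the acetal oxygen and is twisted out of the ring plane, so the same catalyst is not relied on there. The C2 hydroxyl of 14 directs an internal hydride delivery instead, giving the anti diol 15 as one diastereomer.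

**13 to 11 and 12.** The C3–C2 bond (methylene to the ring B carbonyl) is cut by a crossed Claisen condensation. Ring A is the nucleophile (methyl ketone 11) and ring B the electrophile (ester 12), because a benzoate with two ortho substituents on ring A would be a poor acyl acceptor. The hindered ketone cannot condense with itself.

**11 to 9 (with 10), 9 to 7 (with 8), 7 to 6, 6 to 4 (with 5).** The prenyl group is cut at its double bond to the allyl compound 9 and the trisubstituted alkene 10 (cross metathesis). The acetal is removed (7, with 8). The C6–allyl bond is then traced to the allyl ether 6 by an aromatic Claisen rearrangement, and 6 to phenol 4 and allyl bromide 5. Metalation and prenylation of the ring is not used. An aryl bromide undergoes halogen–metal exchange with alkyllithium bases, and amide bases would have to choose among three flanked ring positions. In 6, one of the two positions ortho to the ether oxygen is blocked by the acetyl group, so the sigmatropic shift can place the allyl group only at C6.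

**4 to 1 and 2 (through 3).** The acetyl group is cut off by Friedel–Crafts disconnection. In symmetric 1 the two positions next to bromine are equivalent and are the ones para to a methoxy group, so only one ketone (3) is expected. The Lewis acid then cleaves the methyl ether chelated to the new carbonyl. That differentiates the two oxygens as the target requires: the one ortho to the carbonyl becomes the C5 oxygen, the other stays as the C7 methoxy group.

## Alternatives that were turned down

**Alternative 1:** The C2–C3 bond of the silyl-protected flavanone A1 is cut, leading back to the racemic 2-aryl-4-methylene-1,3-benzodioxine A2. In the forward direction a chiral acid ionises A2 to an oxocarbenium–enol ion pair, and the enol carbon returns to C2. This forms C2–C3, closes ring C and makes both enantiomers of A2 converge on one enantiomer of A1.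
- For it: the flavanone oxidation level is reached directly, no redox adjustment at C4 is needed, and the only step after A1 is a fluoride desilylation. That end game avoids acid on the prenyl group and is better than the acid deprotection used here.
- Against it: the stereochemistry depends on a chiral counter-anion controlling the face of a 2-aryl oxocarbenium ion that the trimethoxyphenyl ring stabilises. Such an ion is long-lived and loosely paired, so facial control is not secured by anything in the substrate. The acid also meets a prenyl alkene next to a silyl ether, and A1 can racemise under the same acid by ring opening. A2 needs a methylenation of a benzodioxinone, and its ring A requires the same prenylated building block as here.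
- Comparison: the chosen route costs two redox steps at C4. In return it sets C2 by a ketone reduction of predictable facial sense and never breaks the C2–O bond afterwards.

**Alternative 2:** The C3–C4 and O1–C2 bonds of chromanol A3 are cut together, leading to the symmetric aldehyde A4 and the styrene A5. In the forward direction A4 is converted with an orthoformate into an ortho-quinone methide oxocarbenium ion, which undergoes a hetero-Diels–Alder addition to A5 under a chiral Brønsted acid, closing ring C.
- For it: it is the most convergent plan, with two bonds and the ring formed in one step from two simple pieces. The symmetry of A4 settles which oxygen becomes O1 and which stays at C5. On convergence and on the count of steps to the ring system it is clearly stronger than the chosen route.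
- Against it: A3 has no prenyl group and carries C4 as a methyl ether. The prenyl group would have to go in afterwards (allylation, rearrangement and metathesis, as here, but on a more advanced compound). The benzylic methyl ether would have to be turned into a ketone in the presence of two electron-rich rings, which is not a routine step. C2 would be set in a cycloaddition of a cationic heterodiene whose enantiofacial control by a chiral acid is uncertain, and the electron-rich A5 is prone to acid-induced oligomerisation.
- Comparison: the chosen route is longer and linear, but each stereochemical and regiochemical outcome follows from a well-understood control element, and the prenyl group is in place before the stereocentre exists.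

**Alternative 3:** The C4–C4a bond of the dimethoxy flavanone A6 is cut, leading to the (S)-3-aryloxy-3-arylpropanoic acid A7, whose aryl ether ring is symmetric. In the forward direction the activated carboxyl group acylates the position ortho to the ether oxygen and closes ring C.
- For it: the two ortho positions of A7 are equivalent, so there is no regiochemical question. The ring A building block carries no halogen, so its prenyl group can be introduced by directed metalation. The sequence is shorter than the chosen one, and on step economy it is the stronger plan.
- Against it: Friedel–Crafts activation means a strong Brønsted or Lewis acid in the presence of the prenyl alkene. It also acts on a doubly activated benzylic aryl ether at C2 that can ionise or eliminate to the unsaturated acid, which would lose or racemise the stereocentre. The C2–O bond would have to be made by substitution at a benzylic carbon with a hindered phenol. A6 still needs a selective demethylation at C5 with a Lewis acid next to the prenyl group.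
- Comparison: the chosen route closes ring C under basic, non-electrophilic conditions, keeps the C2–O bond untouched, and needs only a mild acetal cleavage at the end, at the price of more steps.

Key step: step 9

Assumption: the (S,S)-TsDPEN ruthenium catalyst is taken to reduce the ring B ketone of 13 with the same facial sense as acetophenone, giving the (S)-carbinol. If the sense were reversed on this substrate, the (R,R) ligand would be used with no other change.

## Route

Step 1
Reactants: 1 1-bromo-3,5-dimethoxybenzene; 2 acetyl chloride
Product: 4 1-(2-bromo-6-hydroxy-4-methoxyphenyl)ethanone, via dimethoxy ketone 3 (not isolated)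
Conditions: AcCl, AlCl3 (3 equiv), CH2Cl2, 0 °C to 40 °C; then ice-water
Reagents that add atoms: acetyl chloride (2), CC(=O)Cl
Why: Friedel–Crafts acylation at the position next to bromine, which is para to one methoxy group and ortho to the other (both such positions of 1 are equivalent, and the position between the two methoxy groups is more hindered and has no para donor); excess AlCl3 then cleaves the methyl ether chelated to the new carbonyl (chelation-controlled ortho-demethylation) and should leave the para methoxy group alone.

Step 2
Reactants: 4 1-(2-bromo-6-hydroxy-4-methoxyphenyl)ethanone; 5 allyl bromide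
Product: 6 1-[2-bromo-4-methoxy-6-(prop-2-enyloxy)phenyl]ethanone
Conditions: allyl bromide, K2CO3, DMF, 60 °C
Reagents that add atoms: allyl bromide (5), C=CCBr
Why: Williamson ether synthesis; the phenoxide of the chelated phenol is alkylated on oxygen by the allylic bromide in a dipolar aprotic solvent.

Step 3
Reactants: 6 1-[2-bromo-4-methoxy-6-(prop-2-enyloxy)phenyl]ethanone
Product: 7 1-[2-bromo-6-hydroxy-4-methoxy-5-(prop-2-enyl)phenyl]ethanone
Conditions: N,N-diethylaniline, 190 °C
Reagents that add atoms: none
Why: Aromatic Claisen rearrangement ([3,3]-sigmatropic shift, then tautomerisation); one of the two positions ortho to the ether oxygen carries the acetyl group, so the allyl group can settle only at the free one, the future C6.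

Step 4
Reactants: 7 1-[2-bromo-6-hydroxy-4-methoxy-5-(prop-2-enyl)phenyl]ethanone; 8 chloromethyl methyl ether
Product: 9 1-[2-bromo-4-methoxy-6-(methoxymethoxy)-5-(prop-2-enyl)phenyl]ethanone
Conditions: NaH (1.1 equiv), DMF, 0 °C; MOMCl, 0 °C to rt
Reagents that add atoms: chloromethyl methyl ether (8), COCCl
Why: O-alkylation of the sodium phenoxide; the phenol is far more acidic than the methyl ketone, so one equivalent of base should deprotonate only oxygen, and the acetal is stable to all bases and catalysts used up to step 10.

Step 5
Reactants: 9 1-[2-bromo-4-methoxy-6-(methoxymethoxy)-5-(prop-2-enyl)phenyl]ethanone; 10 2-methylbut-2-ene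
Product: 11 1-[2-bromo-4-methoxy-6-(methoxymethoxy)-5-(3-methylbut-2-enyl)phenyl]ethanone
Conditions: RuCl2(=CHPh)(PCy3)(H2IMes) (second-generation Grubbs catalyst, 5 mol %), 2-methylbut-2-ene (excess), CH2Cl2, 40 °C, sealed vessel
Reagents that add atoms: 2-methylbut-2-ene (10), CC=C(C)C
Why: Olefin cross metathesis; the terminal alkene exchanges its methylene for the isopropylidene unit of the alkene used in excess, propene leaves, and the trisubstituted product should not re-enter the catalytic cycle.

Step 6
Reactants: 11 1-[2-bromo-4-methoxy-6-(methoxymethoxy)-5-(3-methylbut-2-enyl)phenyl]ethanone; 12 methyl 3,4,5-trimethoxybenzoate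
Product: 13 1-[2-bromo-4-methoxy-6-(methoxymethoxy)-5-(3-methylbut-2-enyl)phenyl]-3-(3,4,5-trimethoxyphenyl)propane-1,3-dione
Conditions: NaH (3 equiv), THF, 65 °C; then 1 M HCl to pH 5, 0 °C
Reagents that add atoms: methyl 3,4,5-trimethoxybenzoate (12), COC(=O)c1cc(OC)c(OC)c(OC)c1
Why: Crossed Claisen condensation; the enolate of the doubly ortho-substituted methyl ketone cannot self-condense and attacks the unhindered aryl ester, and deprotonation of the 1,3-diketone drives the equilibrium.

Step 7
Reactants: 13 1-[2-bromo-4-methoxy-6-(methoxymethoxy)-5-(3-methylbut-2-enyl)phenyl]-3-(3,4,5-trimethoxyphenyl)propane-1,3-dione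
Product: 14 (3S)-1-[2-bromo-4-methoxy-6-(methoxymethoxy)-5-(3-methylbut-2-enyl)phenyl]-3-hydroxy-3-(3,4,5-trimethoxyphenyl)propan-1-one
Conditions: RuCl(p-cymene)[(S,S)-TsDPEN] (2 mol %), HCO2H–Et3N (5:2), DMF, 40 °C
Reagents that add atoms: none
Why: Asymmetric transfer hydrogenation by outer-sphere, metal–ligand bifunctional hydride transfer; the catalyst should take the carbonyl next to ring B, which can lie coplanar with its aryl group and make the CH/π contact with the cymene ligand, while the carbonyl on ring A is twisted by its bromine and acetal neighbours; the (S,S) ligand sets the flavanone C2 carbinol as S, as for acetophenone.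

Step 8
Reactants: 14 (3S)-1-[2-bromo-4-methoxy-6-(methoxymethoxy)-5-(3-methylbut-2-enyl)phenyl]-3-hydroxy-3-(3,4,5-trimethoxyphenyl)propan-1-one
Product: 15 (1S,3S)-1-[2-bromo-4-methoxy-6-(methoxymethoxy)-5-(3-methylbut-2-enyl)phenyl]-3-(3,4,5-trimethoxyphenyl)propane-1,3-diol
Conditions: Me4NBH(OAc)3 (5 equiv), MeCN–AcOH (1:1), −30 °C to −20 °C; then aq. sodium potassium tartrate
Reagents that add atoms: none
Why: Evans–Saksena reduction; the existing hydroxyl exchanges an acetate on boron and hydride is delivered internally through a chair-like six-membered transition state, which should give the 1,3-anti diol, that is S at the new carbinol (flavanone C4).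

Step 9
Reactants: 15 (1S,3S)-1-[2-bromo-4-methoxy-6-(methoxymethoxy)-5-(3-methylbut-2-enyl)phenyl]-3-(3,4,5-trimethoxyphenyl)propane-1,3-diol
Product: 16 (2S,4S)-7-methoxy-5-(methoxymethoxy)-6-(3-methylbut-2-enyl)-2-(3,4,5-trimethoxyphenyl)chroman-4-ol
Conditions: Pd(OAc)2 (5 mol %), 2-(di-tert-butylphosphino)-1,1'-binaphthyl (6 mol %), Cs2CO3 (2 equiv), toluene, 70 °C
Reagents that add atoms: none
Why: Zerovalent palladium, formed in the flask from Pd(OAc)2 and the bulky electron-rich phosphine, inserts into the C8a–Br bond; the caesium alkoxide of the C2 hydroxyl replaces bromide on divalent palladium to give a seven-membered alkoxo(aryl)palladacycle, and C–O reductive elimination forms O1–C8a. The closest known reaction type is the intramolecular palladium-catalysed etherification of aryl bromides with primary and secondary alcohols to chromans and related oxygen heterocycles. Ring C closes as a six-membered ring by a formal 6-exo attack of oxygen on the sp2 carbon C8a. No stereocentre is formed: C2 stays S because only the O–aryl bond is made and the C2–O bond is never broken, and C4 is not involved. The step needs site selectivity between the two hydroxyls, and ring size secures it, since the C4 hydroxyl could reach C8a only through a four-membered ring. It also needs reductive elimination to outrun β-hydride elimination from the secondary alkoxide, which is the reason for the hindered di-tert-butylphosphine. The bromide is meta to both ring oxygens, so oxidative addition is not slowed by donor conjugation, and the prenyl alkene is para to C8a and cannot reach the arylpalladium for a Heck cyclisation. Because C4 is still an alcohol, the substrate has no β-hydroxy ketone unit that carbonate could cleave by retro-aldol reaction or dehydrate.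

Step 10
Reactants: 16 (2S,4S)-7-methoxy-5-(methoxymethoxy)-6-(3-methylbut-2-enyl)-2-(3,4,5-trimethoxyphenyl)chroman-4-ol
Product: 17 (2S)-7-methoxy-5-(methoxymethoxy)-6-(3-methylbut-2-enyl)-2-(3,4,5-trimethoxyphenyl)chroman-4-one
Conditions: Dess–Martin periodinane (1.5 equiv), pyridine, CH2Cl2, 0 °C to rt
Reagents that add atoms: none
Why: Dess–Martin oxidation of the secondary benzylic alcohol to the ketone; the buffered, non-basic medium should avoid the retro-oxa-Michael ring opening that would racemise C2, and the alkene and acetal are inert to the reagent.

Step 11
Reactants: 17 (2S)-7-methoxy-5-(methoxymethoxy)-6-(3-methylbut-2-enyl)-2-(3,4,5-trimethoxyphenyl)chroman-4-one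
Product: 18 artoflavanone, (2S)-5-hydroxy-7-methoxy-6-(3-methylbut-2-enyl)-2-(3,4,5-trimethoxyphenyl)chroman-4-one
Conditions: HCl (1.25 M in MeOH), THF, 0 °C to rt
Reagents that add atoms: none
Why: Acid-catalysed acetal cleavage by transacetalisation to methanol; the peri carbonyl makes this acetal labile, and the hydrogen bond it forms with the freed phenol lowers the tendency of that oxygen to add to the prenyl alkene, so dilute acid at or below room temperature should suffice.

## Compound list

1 | 1-bromo-3,5-dimethoxybenzene | COc1cc(Br)cc(OC)c1 | starting material
2 | acetyl chloride | CC(=O)Cl | starting material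
3 | 1-(2-bromo-4,6-dimethoxyphenyl)ethanone | CC(=O)c1c(Br)cc(OC)cc1OC | intermediate (not isolated)
4 | 1-(2-bromo-6-hydroxy-4-methoxyphenyl)ethanone | CC(=O)c1c(Br)cc(OC)cc1O | intermediate
5 | allyl bromide (3-bromoprop-1-ene) | C=CCBr | starting material
6 | 1-[2-bromo-4-methoxy-6-(prop-2-enyloxy)phenyl]ethanone | CC(=O)c1c(Br)cc(OC)cc1OCC=C | intermediate
7 | 1-[2-bromo-6-hydroxy-4-methoxy-5-(prop-2-enyl)phenyl]ethanone | CC(=O)c1c(Br)cc(OC)c(CC=C)c1O | intermediate
8 | chloromethyl methyl ether | COCCl | starting material
9 | 1-[2-bromo-4-methoxy-6-(methoxymethoxy)-5-(prop-2-enyl)phenyl]ethanone | CC(=O)c1c(Br)cc(OC)c(CC=C)c1OCOC | intermediate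
10 | 2-methylbut-2-ene | CC=C(C)C | starting material
11 | 1-[2-bromo-4-methoxy-6-(methoxymethoxy)-5-(3-methylbut-2-enyl)phenyl]ethanone | CC(=O)c1c(Br)cc(OC)c(CC=C(C)C)c1OCOC | intermediate
12 | methyl 3,4,5-trimethoxybenzoate | COC(=O)c1cc(OC)c(OC)c(OC)c1 | starting material
13 | 1-[2-bromo-4-methoxy-6-(methoxymethoxy)-5-(3-methylbut-2-enyl)phenyl]-3-(3,4,5-trimethoxyphenyl)propane-1,3-dione | COc1cc(Br)c(C(=O)CC(=O)c2cc(OC)c(OC)c(OC)c2)c(OCOC)c1CC=C(C)C | intermediate
14 | (3S)-1-[2-bromo-4-methoxy-6-(methoxymethoxy)-5-(3-methylbut-2-enyl)phenyl]-3-hydroxy-3-(3,4,5-trimethoxyphenyl)propan-1-one | COc1cc(Br)c(C(=O)C[C@H](O)c2cc(OC)c(OC)c(OC)c2)c(OCOC)c1CC=C(C)C | intermediate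
15 | (1S,3S)-1-[2-bromo-4-methoxy-6-(methoxymethoxy)-5-(3-methylbut-2-enyl)phenyl]-3-(3,4,5-trimethoxyphenyl)propane-1,3-diol | COc1cc(Br)c([C@@H](O)C[C@H](O)c2cc(OC)c(OC)c(OC)c2)c(OCOC)c1CC=C(C)C | intermediate
16 | (2S,4S)-7-methoxy-5-(methoxymethoxy)-6-(3-methylbut-2-enyl)-2-(3,4,5-trimethoxyphenyl)chroman-4-ol (2,4-cis) | COc1cc2c(c(OCOC)c1CC=C(C)C)[C@@H](O)C[C@@H](c1cc(OC)c(OC)c(OC)c1)O2 | intermediate
17 | (2S)-7-methoxy-5-(methoxymethoxy)-6-(3-methylbut-2-enyl)-2-(3,4,5-trimethoxyphenyl)chroman-4-one | COc1cc2c(c(OCOC)c1CC=C(C)C)C(=O)C[C@@H](c1cc(OC)c(OC)c(OC)c1)O2 | intermediate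
18 | artoflavanone, (2S)-5-hydroxy-7-methoxy-6-(3-methylbut-2-enyl)-2-(3,4,5-trimethoxyphenyl)chroman-4-one | COc1cc2c(c(O)c1CC=C(C)C)C(=O)C[C@@H](c1cc(OC)c(OC)c(OC)c1)O2 | target

## Step count and least certain steps

Total: 11 steps. Longest linear sequence: 11 steps, from 1 to 18; compounds 2, 5, 8, 10 and 12 are purchased.

**Step 9 (key step).** The most likely failure is β-hydride elimination from the alkoxo(aryl)palladium intermediate of the secondary benzylic alkoxide, which would reduce the C–Br bond and oxidise the carbinol. Palladium could also be tied up as a chelate of the 1,3-diol. The fallback closes the same bond without a transition metal, through an aryne. It sets out from 15, which is treated with excess lithium 2,2,6,6-tetramethylpiperidide (LiTMP) in THF at −78 °C and warmed to room temperature. The base removes both hydroxyl protons and the single ring proton at C8, which is acidified by the flanking bromine and methoxy group. Loss of LiBr should give the C8a–C8 aryne F1, which is not isolated. The tethered C2 alkoxide adds at C8a in a six-membered closure, and the C7 methoxy group directs a nucleophile to that same, remote aryne carbon. Protonation of the C8 anion gives 16, where the fallback rejoins the route.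

**Step 7.** Hydride transfer may go to the wrong carbonyl or stall because the diketone sits as its enol or as a ruthenium diketonate. The β-hydroxy ketone may also dehydrate to the enone, which would erode the enantiomeric purity. The fallback builds the carbinol by C–B bond formation instead of carbonyl reduction. It sets out from 11, which is condensed with 3,4,5-trimethoxybenzaldehyde (KOH, EtOH, rt; Claisen–Schmidt) to the (E)-chalcone F2. Enantioselective conjugate borylation follows (CuCl, NaOtBu, (R)-1-[(S)-2-(diphenylphosphino)ferrocenyl]ethyldicyclohexylphosphine or its enantiomer as needed for the S product, B2pin2, MeOH, THF, rt) and should give the (3S)-β-boryl ketone F3. Oxidation with NaBO3·4H2O in THF–water proceeds with retention and leads back to 14.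

**Step 8.** Internal hydride delivery to the twisted, doubly ortho-substituted aryl ketone may be slow, which would leave room for undirected reduction and poor diastereocontrol. The fallback gives up the anti requirement, since this carbon becomes the C4 carbonyl. It sets out from 14, which is reduced with external hydride on the boron chelate (Et2BOMe, NaBH4, THF–MeOH, −78 °C; Narasaka–Prasad reduction) to the syn (1R,3S)-diol F4. Under the conditions of step 9, F4 should close to the 2,4-trans (2S,4R)-chromanol F5, and under the conditions of step 10 F5 gives 17, where the fallback rejoins the route.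

**Step 11.** Protonation of the prenyl alkene, followed by capture of the cation by the neighbouring C5 oxygen or by methanol, may compete with acetal cleavage. Acid-induced ring opening could also erode the configuration at C2. The fallback changes the order of events so that no prenyl group is present when acid is used. It sets out from 9 and omits step 5. The conditions of steps 6 to 10 are applied to the allyl series, giving in turn the allyl diketone F6, the allyl (3S)-hydroxy ketone F7, the allyl (1S,3S)-diol F8, the allyl (2S,4S)-chromanol F9 and the allyl flavanone methoxymethyl ether F10. Acid cleavage of the acetal (conditions of step 11) then gives the 6-allyl-5-hydroxyflavanone F11, whose terminal alkene cannot form a tertiary cation. A final cross metathesis with 10 (catalyst and conditions of step 5) leads to 18.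

## Further compounds

F1 | step 9 | (1S,3S)-1-[4-methoxy-6-(methoxymethoxy)-5-(3-methylbut-2-enyl)-2,3-didehydrophenyl]-3-(3,4,5-trimethoxyphenyl)propane-1,3-diol (aryne between C8a and C8, present as its dilithium alkoxide, not isolated) | COC1=C(CC=C(C)C)C(OCOC)=C([C@@H](O)C[C@H](O)c2cc(OC)c(OC)c(OC)c2)C#C1
F2 | step 7 | (E)-1-[2-bromo-4-methoxy-6-(methoxymethoxy)-5-(3-methylbut-2-enyl)phenyl]-3-(3,4,5-trimethoxyphenyl)prop-2-en-1-one | COc1cc(Br)c(C(=O)/C=C/c2cc(OC)c(OC)c(OC)c2)c(OCOC)c1CC=C(C)C
F3 | step 7 | (3S)-1-[2-bromo-4-methoxy-6-(methoxymethoxy)-5-(3-methylbut-2-enyl)phenyl]-3-(4,4,5,5-tetramethyl-1,3,2-dioxaborolan-2-yl)-3-(3,4,5-trimethoxyphenyl)propan-1-one | COc1cc(Br)c(C(=O)C[C@H](B2OC(C)(C)C(C)(C)O2)c2cc(OC)c(OC)c(OC)c2)c(OCOC)c1CC=C(C)C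
F4 | step 8 | (1R,3S)-1-[2-bromo-4-methoxy-6-(methoxymethoxy)-5-(3-methylbut-2-enyl)phenyl]-3-(3,4,5-trimethoxyphenyl)propane-1,3-diol | COc1cc(Br)c([C@H](O)C[C@H](O)c2cc(OC)c(OC)c(OC)c2)c(OCOC)c1CC=C(C)C
F5 | step 8 | (2S,4R)-7-methoxy-5-(methoxymethoxy)-6-(3-methylbut-2-enyl)-2-(3,4,5-trimethoxyphenyl)chroman-4-ol | COc1cc2c(c(OCOC)c1CC=C(C)C)[C@H](O)C[C@@H](c1cc(OC)c(OC)c(OC)c1)O2
F6 | step 11 | 1-[2-bromo-4-methoxy-6-(methoxymethoxy)-5-(prop-2-enyl)phenyl]-3-(3,4,5-trimethoxyphenyl)propane-1,3-dione | COc1cc(Br)c(C(=O)CC(=O)c2cc(OC)c(OC)c(OC)c2)c(OCOC)c1CC=C
F7 | step 11 | (3S)-1-[2-bromo-4-methoxy-6-(methoxymethoxy)-5-(prop-2-enyl)phenyl]-3-hydroxy-3-(3,4,5-trimethoxyphenyl)propan-1-one | COc1cc(Br)c(C(=O)C[C@H](O)c2cc(OC)c(OC)c(OC)c2)c(OCOC)c1CC=C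
F8 | step 11 | (1S,3S)-1-[2-bromo-4-methoxy-6-(methoxymethoxy)-5-(prop-2-enyl)phenyl]-3-(3,4,5-trimethoxyphenyl)propane-1,3-diol | COc1cc(Br)c([C@@H](O)C[C@H](O)c2cc(OC)c(OC)c(OC)c2)c(OCOC)c1CC=C
F9 | step 11 | (2S,4S)-7-methoxy-5-(methoxymethoxy)-6-(prop-2-enyl)-2-(3,4,5-trimethoxyphenyl)chroman-4-ol | COc1cc2c(c(OCOC)c1CC=C)[C@@H](O)C[C@@H](c1cc(OC)c(OC)c(OC)c1)O2
F10 | step 11 | (2S)-7-methoxy-5-(methoxymethoxy)-6-(prop-2-enyl)-2-(3,4,5-trimethoxyphenyl)chroman-4-one | COc1cc2c(c(OCOC)c1CC=C)C(=O)C[C@@H](c1cc(OC)c(OC)c(OC)c1)O2
F11 | step 11 | (2S)-5-hydroxy-7-methoxy-6-(prop-2-enyl)-2-(3,4,5-trimethoxyphenyl)chroman-4-one | COc1cc2c(c(O)c1CC=C)C(=O)C[C@@H](c1cc(OC)c(OC)c(OC)c1)O2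
A1 | alternative 1 | (2S)-5-(tert-butyldimethylsilyloxy)-7-methoxy-6-(3-methylbut-2-enyl)-2-(3,4,5-trimethoxyphenyl)chroman-4-one | COc1cc2c(c(O[Si](C)(C)C(C)(C)C)c1CC=C(C)C)C(=O)C[C@@H](c1cc(OC)c(OC)c(OC)c1)O2
A2 | alternative 1 | racemic 5-(tert-butyldimethylsilyloxy)-7-methoxy-4-methylidene-6-(3-methylbut-2-enyl)-2-(3,4,5-trimethoxyphenyl)-4H-1,3-benzodioxine | COc1cc2c(c(O[Si](C)(C)C(C)(C)C)c1CC=C(C)C)C(=C)OC(c1cc(OC)c(OC)c(OC)c1)O2
A3 | alternative 2 | (2S,4S)-4,7-dimethoxy-2-(3,4,5-trimethoxyphenyl)chroman-5-ol | COc1cc2c(c(O)c1)[C@@H](OC)C[C@@H](c1cc(OC)c(OC)c(OC)c1)O2
A4 | alternative 2 | 2,6-dihydroxy-4-methoxybenzaldehyde | COc1cc(O)c(C=O)c(O)c1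
A5 | alternative 2 | 3,4,5-trimethoxystyrene | C=Cc1cc(OC)c(OC)c(OC)c1
A6 | alternative 3 | (2S)-5,7-dimethoxy-6-(3-methylbut-2-enyl)-2-(3,4,5-trimethoxyphenyl)chroman-4-one | COc1cc2c(c(OC)c1CC=C(C)C)C(=O)C[C@@H](c1cc(OC)c(OC)c(OC)c1)O2
A7 | alternative 3 | (3S)-3-[3,5-dimethoxy-4-(3-methylbut-2-enyl)phenoxy]-3-(3,4,5-trimethoxyphenyl)propanoic acid | OC(=O)C[C@@H](c1cc(OC)c(OC)c(OC)c1)Oc1cc(OC)c(CC=C(C)C)c(OC)c1
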